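All runs are simulated from invented constants; noise was put on by code.

Late in the two earlier runs the readings of the complex with one exchanged agreed: the ochre run read 13% and the grey run 13% at 12.0 min, though the grey run held more protic impurity than the ochre run.

| flask | starting complex | incoming ligand | protic impurity | remark | time |
|---|---|---|---|---|---|
| ochre | 2.0 × 10⁻⁴ M | 0.60 mM | 0.010 mM | run made earlier |  |
| grey | 2.0 × 10⁻⁴ M | 0.60 mM | 0.015 mM | run made earlier |  |
| flask | 2.0 × 10⁻⁴ M | 0.600 mM | 0.0200 mM |  | 15 min |

| run | time / min | complex with one exchanged / % | complex with three exchanged / % |
|---|---|---|---|
| ochre | 3.00 | 21 | 26 |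
| ochre | 6.00 | 14 | 20 |
| ochre | 10.0 | 17 | 17 |
| ochre | 12.0 | 13 | 17 |
| grey | 1.00 | 31 | 24 |
| grey | 2.00 | 24 | 30 |
| grey | 5.00 | 22 | 22 |
| grey | 12.0 | 13 | 11 |

(each reading ± 2 percentage points)

- the earlier runs were read with a standard deviation of 2 percentage points

* equivalents of incoming ligand to starting complex, everything else as given, that leave most complex with one exchanged at 15 min
* the amount of complex with one exchanged then, in percent of the starting complex charged
* the amount of complex with one exchanged with the amounts as given

From the grey run's fall from 24% at 2.00 min to 13% at 12.0 min I reckoned 11.3 min, the late half-life: the time in which the reading of the complex with one exchanged halves once the first minutes are over. My first doubt was the ochre run, whose own readings give 13.0 min, but each reading carries a scatter of 2 points, so I kept the grey value as a reading of the same thing.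

My second doubt was the protic impurity. If the fall went with its charge, the half-life should have shortened by a factor of 1.50 from ochre to grey, and the readings showed 1.15. In the flask its charge is 3.33% of the charge of incoming ligand, far less than the incoming ligand, so I did not shorten the half-life for this flask. Carried from the grey run's reading of 13% over a further 3.00 min, it gave me an estimate of about 10.8% of complex with one exchanged for the flask as charged.

The forecast gave 5.4% for the flask as charged and 8.5% at 1.15 equiv, holding that the loss “looks proportional to impurity”; there my reckoning differed from it.

The flask gave 9.62% as charged, and 13.9% at 1.46 equiv.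

    protic impurity + incoming ligand → quenched reagent (k = 79.0 L mol⁻¹ s⁻¹)
    complex with one exchanged + incoming ligand ⇌ leaving ligand + complex with two exchanged (K = 0.240, k = 310 L mol⁻¹ s⁻¹)
    complex with two exchanged → side product (k = 0.0240 s⁻¹)
    complex with two exchanged + incoming ligand ⇌ leaving ligand + complex with three exchanged (K = 7.00, k = 140 L mol⁻¹ s⁻¹)
    starting complex + incoming ligand ⇌ leaving ligand + complex with one exchanged (K = 1.40, k = 150 L mol⁻¹ s⁻¹)

Carried from the flask's 15.7% at 7.50 min, the late half-life of 11.3 min gives 9.91% at 15 min, and the protic impurity, whose half-life by its own step at the charged amounts is 0.24 min, far shorter than 11.3 min, stood at 0.00748% of its charge at 7.50 min while side product rose from 48.5% then to 69.6% at 15.0 min. Carried 3.00 min past the last reading of the ochre run, from its 11.5% of complex with one exchanged without scatter at 12.0 min, the same half-life gives 9.57%, and the ochre run taken on to 15 min held 9.43%.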